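**Plan**

1. Retrosynthesis: the enol OH of the target, 2-hydroxy-3-[(2S)-2-acetoxypropyl]-5,6,8-trimethoxy-1,4-naphthoquinone, is first masked as a tert-butyl ether. Both aryl–carbonyl bonds of the quinone ring (C8a–C1 and C4a–C4) are then cut together, and the freed O=C–C(alkyl)=C(O)–C=O unit is closed on itself (C1 to C4) into a cyclobut-3-ene-1,2-dione. Last, the ring–CH2 bond of the side chain is cut.
2. Enabling feature: quinone carbons C1–C4 (two carbonyls flanking an oxygen-bearing and an alkyl-bearing alkene carbon) are a squaric-acid-type four-membered ring once C1 and C4 are joined. The benzo ring offers a metalated carbon (future C8a) next to its only free ortho C–H (future C4a). Carbonyl addition followed by 4π opening and 6π closure therefore enlarges the four-membered ring into the quinone ring, with the OH/alkyl placement fixed.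
3. Forward: the β-oxido organolithium from (S)-1-chloropropan-2-ol (1) is added to di-tert-butyl squarate (2), joining the side chain to the bought four-membered ring. Acetylation and loss of one tert-butyl group give the cyclobutenedione. The aryllithium is then added and a one-flask ring expansion/oxidation builds the quinone ring onto the bought arene. Acid removes the last tert-butyl group.
4. Stereochemistry: the single (S) carbinol centre is bought with 1; no bond to it is made or broken, and no other stereocentre survives in the target.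

Key step: step 3

Remark: di-tert-butyl squarate is taken as a catalogue squaric acid diester; tert-butyl is chosen because one group leaves as 2-methylpropene in step 2 and the other under mild acid in step 4.

**Step 1**
Reactants: 1 (S)-1-chloropropan-2-ol; 2 di-tert-butyl squarate (3,4-di-tert-butoxycyclobut-3-ene-1,2-dione)
Product: 6 2,3-di-tert-butoxy-4-hydroxy-4-[(2S)-2-hydroxypropyl]cyclobut-2-en-1-one (epimers at C4), via lithium chloroalkoxide 3 (not isolated), via β-oxido organolithium 4 (not isolated), via dilithium dialkoxide adduct 5 (not isolated)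
Conditions: n-BuLi (1.0 equiv), THF, −78 °C; lithium naphthalenide (LiC10H8, 2.0 equiv), −78 °C, 5 h; then 2 in THF, −78 °C; sat. aq. NH4Cl, −78 °C
Reagents that add atoms: none
Why: O-lithiation followed by reductive lithiation of the C–Cl bond should give the β-oxido organolithium 4 (a functionalized organolithium in which the O–Li group is too poor a leaving group for β-elimination at −78 °C), which adds 1,2 to one carbonyl of the squarate (organolithium addition to a squaric ester); the (S) centre is bought and untouched, and the new ring carbinol centre forms as an epimer mixture that is erased in step 2.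

**Step 2**
Reactants: 6 2,3-di-tert-butoxy-4-hydroxy-4-[(2S)-2-hydroxypropyl]cyclobut-2-en-1-one
Product: 9 3-tert-butoxy-4-[(2S)-2-acetoxypropyl]cyclobut-3-ene-1,2-dione, via secondary monoacetate 7 (not isolated), via tertiary trifluoroacetate 8 (not isolated)
Conditions: Ac2O (1.1 equiv), pyridine, CH2Cl2, 0 °C to rt; then (CF3CO)2O (1.3 equiv), −20 to 0 °C; aq. NaHCO3
Reagents that add atoms: acetic anhydride CC(=O)OC(C)=O
Why: Ac2O/pyridine should esterify only the unhindered secondary alcohol, and O-trifluoroacetylation of the tertiary carbinol then triggers ionization to an oxygen-stabilized cyclobutenyl cation that sheds 2-methylpropene from its oxocarbenium oxygen to give the 1,2-dione (the standard conversion of squarate adducts into 3-alkoxy-4-alkylcyclobutenediones), without involving the stereocentre.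

**Step 3**
Reactants: 9 3-tert-butoxy-4-[(2S)-2-acetoxypropyl]cyclobut-3-ene-1,2-dione; 10 1-bromo-2,4,5-trimethoxybenzene
Product: 16 2-tert-butoxy-3-[(2S)-2-acetoxypropyl]-5,6,8-trimethoxy-1,4-naphthoquinone, via 2,4,5-trimethoxyphenyllithium 11 (not isolated), via lithium cyclobutenolate adduct 12 (not isolated), via 4-aryl-4-hydroxycyclobutenone 13 (not isolated), via (Z)-dienylketene 14 (not isolated), via naphthalene-1,4-diol 15 (not isolated)
Conditions: 10, n-BuLi (1.0 equiv), THF, −78 °C; cannulated into 9 (1.05 equiv), THF, −78 °C; AcOH (1.0 equiv), −78 °C to rt; solvent switched to degassed toluene, 110 °C, 2 h; then Ag2O, rt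
Reagents that add atoms: none
Why: Br/Li exchange gives aryllithium 11, which adds at −78 °C to the C2 carbonyl of 9 (the ketone-like one next to the tert-butoxy-bearing carbon) and so makes the first aryl–carbon bond; on heating, cyclobutenol 13 should undergo conrotatory 4π electrocyclic opening of its C4–C1 bond to dienylketene 14, whose ketene carbon closes onto the aryl C6–H carbon (second aryl–carbon bond), and tautomerization gives hydroquinone 15, which Ag2O dehydrogenates to quinone 16. The closest known reaction type is the Moore rearrangement of 4-aryl-4-hydroxycyclobutenones from squaric acid derivatives to naphthoquinones, here telescoped in one flask. The new six-membered ring is closed by a thermal disrotatory 6π electrocyclization over the ketene C=C, the enol C=C and the aryl C1–C6 π bond. No stereocentre is created that survives: the ring carbinol carbon of 13 becomes sp2, and the (S) side-chain centre is a remote spectator. Three selectivities are needed: carbonyl choice (C2 over the vinylogous-ester C1 carbonyl and over the acetate, secured by the donor tert-butoxy group that deactivates C1 and by inverse addition of one equivalent at −78 °C), torquoselectivity (hydroxyl outward and aryl inward, secured by the donor OH), and the site of closure on the arene (secured because C6 is the only ortho position bearing hydrogen, C2 carrying a methoxy group).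

**Step 4**
Reactants: 16 2-tert-butoxy-3-[(2S)-2-acetoxypropyl]-5,6,8-trimethoxy-1,4-naphthoquinone
Product: 17 2-hydroxy-3-[(2S)-2-acetoxypropyl]-5,6,8-trimethoxy-1,4-naphthoquinone (target)
Conditions: CF3CO2H, CH2Cl2, 0 °C to rt
Reagents that add atoms: none
Why: acidolysis of the vinylogous tert-butyl ester (E1 loss of the tert-butyl cation as 2-methylpropene) should free the enolic hydroxyl of the 2-hydroxy-1,4-naphthoquinone, while the secondary acetate, the three aryl methyl ethers and the stereocentre are inert to anhydrous CF3CO2H.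

**Compound list**

1 | (S)-1-chloropropan-2-ol | C[C@H](O)CCl | starting material
2 | di-tert-butyl squarate (3,4-di-tert-butoxycyclobut-3-ene-1,2-dione) | CC(C)(C)OC1=C(OC(C)(C)C)C(=O)C1=O | starting material
3 | lithium (S)-1-chloropropan-2-olate | C[C@H](O[Li])CCl | intermediate
4 | lithium (S)-1-lithiopropan-2-olate (β-oxido organolithium) | [Li]C[C@H](C)O[Li] | intermediate
5 | dilithium dialkoxide of 6 (squarate 1,2-adduct, epimers at the ring carbinol carbon) | CC(C)(C)OC1=C(OC(C)(C)C)C(O[Li])(C[C@H](C)O[Li])C1=O | intermediate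
6 | 2,3-di-tert-butoxy-4-hydroxy-4-[(2S)-2-hydroxypropyl]cyclobut-2-en-1-one (epimers at C4) | CC(C)(C)OC1=C(OC(C)(C)C)C(O)(C[C@H](C)O)C1=O | intermediate
7 | (2S)-1-(2,3-di-tert-butoxy-1-hydroxy-4-oxocyclobut-2-en-1-yl)propan-2-yl acetate (epimers at the ring carbinol carbon) | CC(C)(C)OC1=C(OC(C)(C)C)C(O)(C[C@H](C)OC(C)=O)C1=O | intermediate
8 | tertiary trifluoroacetate of 7 | CC(C)(C)OC1=C(OC(C)(C)C)C(OC(=O)C(F)(F)F)(C[C@H](C)OC(C)=O)C1=O | intermediate
9 | 3-tert-butoxy-4-[(2S)-2-acetoxypropyl]cyclobut-3-ene-1,2-dione | CC(C)(C)OC1=C(C[C@H](C)OC(C)=O)C(=O)C1=O | intermediate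
10 | 1-bromo-2,4,5-trimethoxybenzene | COc1cc(OC)c(Br)cc1OC | starting material
11 | 2,4,5-trimethoxyphenyllithium | COc1cc(OC)c([Li])cc1OC | intermediate
12 | lithium alkoxide of 13 | COc1cc(OC)c(cc1OC)C1(O[Li])C(OC(C)(C)C)=C(C[C@H](C)OC(C)=O)C1=O | intermediate
13 | 2-[(2S)-2-acetoxypropyl]-3-tert-butoxy-4-hydroxy-4-(2,4,5-trimethoxyphenyl)cyclobut-2-en-1-one (epimers at C4) | COc1cc(OC)c(cc1OC)C1(O)C(OC(C)(C)C)=C(C[C@H](C)OC(C)=O)C1=O | intermediate
14 | (3Z)-2-[(2S)-2-acetoxypropyl]-3-tert-butoxy-4-hydroxy-4-(2,4,5-trimethoxyphenyl)buta-1,3-dien-1-one (dienylketene, aryl cis to the ketene-bearing carbon) | COc1cc(OC)c(cc1OC)/C(O)=C(OC(C)(C)C)\C(C[C@H](C)OC(C)=O)=C=O | intermediate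
15 | 2-tert-butoxy-3-[(2S)-2-acetoxypropyl]-5,6,8-trimethoxynaphthalene-1,4-diol | COc1cc(OC)c2c(O)c(OC(C)(C)C)c(C[C@H](C)OC(C)=O)c(O)c2c1OC | intermediate
16 | 2-tert-butoxy-3-[(2S)-2-acetoxypropyl]-5,6,8-trimethoxy-1,4-naphthoquinone | COc1cc(OC)c2c(c1OC)C(=O)C(C[C@H](C)OC(C)=O)=C(OC(C)(C)C)C2=O | intermediate
17 | 2-hydroxy-3-[(2S)-2-acetoxypropyl]-5,6,8-trimethoxy-1,4-naphthoquinone, i.e. (2S)-1-(3-hydroxy-5,7,8-trimethoxy-1,4-dioxo-1,4-dihydronaphthalen-2-yl)propan-2-yl acetate | COc1cc(OC)c2c(c1OC)C(=O)C(C[C@H](C)OC(C)=O)=C(O)C2=O | target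

**Count**

Total step count: 4. Longest linear sequence: 4 steps (1 → 6 → 9 → 16 → 17).

**Steps most likely to fail**

1. Step 3. What may go wrong: the aryllithium is diverted into the acetate (acyl attack or α-deprotonation) instead of the ring ketone; the electron-rich benzylic carbinol ionizes on protonation; or the hydroxyl rotates inward during ring opening, so that the ketene is trapped by oxygen and not by the arene. Fallback (sets out from 6, comes back at 16): the ester is kept out of the key step. Diol 6 is silylated at the secondary hydroxyl (TBSCl, imidazole, DMF) to 2,3-di-tert-butoxy-4-hydroxy-4-[(2S)-2-(tert-butyldimethylsilyloxy)propyl]cyclobut-2-en-1-one F1. (CF3CO)2O/pyridine should convert this into 3-tert-butoxy-4-[(2S)-2-(tert-butyldimethylsilyloxy)propyl]cyclobut-3-ene-1,2-dione F2. F2 and 10 under the step 3 sequence should give 2-tert-butoxy-3-[(2S)-2-(tert-butyldimethylsilyloxy)propyl]-5,6,8-trimethoxy-1,4-naphthoquinone F3. Buffered HF·pyridine (THF/pyridine, 0 °C) should free 2-tert-butoxy-3-[(2S)-2-hydroxypropyl]-5,6,8-trimethoxy-1,4-naphthoquinone F4, and Ac2O/pyridine returns to 16.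

2. Step 1. What may go wrong: incomplete reductive lithiation, β-elimination of the dianion to propene on warming, or electron transfer from residual naphthalenide to the squarate in place of carbonyl addition. Fallback (sets out from 2, with 10, and comes back at 16): the side chain is joined after the ring expansion by radical C–H alkylation. 2 is reduced with LiAlH(OC(CH3)3)3 (THF, −78 to 0 °C) to 2,3-di-tert-butoxy-4-hydroxycyclobut-2-en-1-one F5. (CF3CO)2O/pyridine should give 3-tert-butoxycyclobut-3-ene-1,2-dione F6. F6 with 10 under the step 3 sequence should give 2-tert-butoxy-5,6,8-trimethoxy-1,4-naphthoquinone F7. (S)-3-acetoxybutanoic acid F8 (from purchased (S)-3-hydroxybutanoic acid with Ac2O/pyridine) is then decarboxylated with AgNO3 (cat.) and (NH4)2S2O8 in MeCN/H2O at 65 °C (Kochi–Anderson type quinone alkylation). The primary (S)-2-acetoxypropyl radical should add at C3, the only free quinone carbon of F7, to give 16; the stereocentre is β to the radical and is not touched.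

3. Step 2. What may go wrong: acyl transfer to the tertiary carbinol, or loss of both tert-butyl groups when the acid set free strips the remaining vinylogous ester during the ionization. Fallback (sets out from 6, through isolated 7, and comes back at 9): the double dealkylation is accepted and one tert-butyl group is put back. Monoacetate 7 is treated with CF3CO2H in CH2Cl2 to give the alkylsemisquaric acid 3-hydroxy-4-[(2S)-2-acetoxypropyl]cyclobut-3-ene-1,2-dione F9. Its acidic enol is O-alkylated with tert-butyl 2,2,2-trichloroacetimidate (CH2Cl2/cyclohexane, rt) to return to 9; alkylation at either oxygen of the vinylogous carboxylate gives the same constitution.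

**Further compounds**

F1 | step 3 | 2,3-di-tert-butoxy-4-hydroxy-4-[(2S)-2-(tert-butyldimethylsilyloxy)propyl]cyclobut-2-en-1-one | CC(C)(C)OC1=C(OC(C)(C)C)C(O)(C[C@H](C)O[Si](C)(C)C(C)(C)C)C1=O
F2 | step 3 | 3-tert-butoxy-4-[(2S)-2-(tert-butyldimethylsilyloxy)propyl]cyclobut-3-ene-1,2-dione | CC(C)(C)OC1=C(C[C@H](C)O[Si](C)(C)C(C)(C)C)C(=O)C1=O
F3 | step 3 | 2-tert-butoxy-3-[(2S)-2-(tert-butyldimethylsilyloxy)propyl]-5,6,8-trimethoxy-1,4-naphthoquinone | COc1cc(OC)c2c(c1OC)C(=O)C(C[C@H](C)O[Si](C)(C)C(C)(C)C)=C(OC(C)(C)C)C2=O
F4 | step 3 | 2-tert-butoxy-3-[(2S)-2-hydroxypropyl]-5,6,8-trimethoxy-1,4-naphthoquinone | COc1cc(OC)c2c(c1OC)C(=O)C(C[C@H](C)O)=C(OC(C)(C)C)C2=O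
F5 | step 1 | 2,3-di-tert-butoxy-4-hydroxycyclobut-2-en-1-one | CC(C)(C)OC1=C(OC(C)(C)C)C(O)C1=O
F6 | step 1 | 3-tert-butoxycyclobut-3-ene-1,2-dione | CC(C)(C)OC1=CC(=O)C1=O
F7 | step 1 | 2-tert-butoxy-5,6,8-trimethoxy-1,4-naphthoquinone | COc1cc(OC)c2c(c1OC)C(=O)C=C(OC(C)(C)C)C2=O
F8 | step 1 | (S)-3-acetoxybutanoic acid | OC(=O)C[C@H](C)OC(C)=O
F9 | step 2 | 3-hydroxy-4-[(2S)-2-acetoxypropyl]cyclobut-3-ene-1,2-dione | OC1=C(C[C@H](C)OC(C)=O)C(=O)C1=O
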